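(The data are calculated for substances that don't exist; the scatter is artificial.)

**The ratio.** E was the product I followed, and what I had to forecast was how strongly it came out against G.

| setting | summer | midnight | flask |
|---|---|---|---|
| Z | 0.10 M | 0.10 M | 0.10 M |
| D | 0.057 mol% | 0.13 mol% | 0.085 mol% |
| remark | run made earlier | run made earlier |  |
| time |  |  | 15 d |

| run | time / d | E / % | G / % |
|---|---|---|---|
| summer | 1.67 | 74.0 | 18.2 |
| summer | 4.00 | 78.7 | 20.4 |
| summer | 8.00 | 78.8 | 20.9 |
| summer | 12.0 | 79.3 | 20.4 |
| midnight | 1.04 | 81.0 | 16.6 |
| midnight | 2.00 | 82.5 | 17.0 |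
| midnight | 5.00 | 83.7 | 17.8 |
| midnight | 12.0 | 82.9 | 18.0 |

(readings scatter by 0.5 percentage points)

- ratio of E to G at 6.0 min
- ratio of E to G at 15 d

- the analysis behind the earlier runs scatters by 0.5 percentage points, standard deviation
- a reading or a percentage of E counts all its forms, free or not

**Two rates.** At the last readings, after 12.0 d, I read E over G as 3.89 in the summer run and 4.61 in the midnight run. I took this as a contest of two rates (kinetic control): the rate into E, which I supposed grew with the [D] charged, against a rate toward G that gained less from it. I measured D by the [D] charged, 0.0570 mM in the summer run and 0.130 mM in the midnight run. With Z at 0.10 M in both runs, that gave the gain, the rise of the late ratio per unit of [D] charged, as 9.84 /mM. For this flask, at 0.0850 mM, I reckoned 4.16. The gain is a late rule, and the first midnight reading came far later than 6.0 min, so I reckoned nothing early.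

**The forecast.** It gave 4.5 at 6.0 min and 4.2 at 15 d, against my 4.16 for that late time, holding that this was “not a common equilibrium”.

**The flask.** It gave 177 at 6.0 min and 4.22 at 15 d, beside the 4.16 from the gain.

    D + E ⇌ J (K = 37.5 /M, k = 63.1 /M/h)
    Z + D → D + E (k = 3900 /M/h)
    D + Q → D + G (k = 2270 /M/h)
    Z ⇌ Q (K = 0.600, k = 0.196 /h)

**What happened.** In this flask Z made E on D from the start, while G came through Q, which was still rising at 6.0 min; at 0.138 d, Q made over Q used, each step taken net, stood at 0.973. By 1.50 d Z was down to 2.48%, and at 15.0 d E stood at 80.8% and G at 19.2%.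

**Richer flask.** The neighbour flask, with 0.25 M of Z at the same loading, held 0.213 mM of D. The gain gives it 5.42; computed at 15 d, that neighbour flask came out lower, at 5.00.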